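Everything rests on cutting ring C of units 1 and 2 between C4 and C4a. The feature exploited is that C4 of each upper unit is a diarylmethine CH joining C4a of its own ring A to C8 of the ring A beneath, trans to the C3 oxygen. C4 is brought in as a formyl carbon on C8 of the lower unit and advanced to a trans-C3,C4-epoxide whose neighbouring C2 carries ring B and a phloroglucinol-type aryl ether. Lewis acid then lets the ether's ortho carbon open the epoxide at C4, forming the C4–C4a bond, ring C and the C4 stereocentre in one operation. Two such cycles, galloylation and hydrogenolysis complete the route.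

Key step: step 10

Assumption: 3,5-bis(benzyloxy)phenol, 3',4'-bis(benzyloxy)acetophenone and 3,4,5-tris(benzyloxy)benzoic acid are bought as such. Flavan numbering (unit 1 top, unit 2 middle, unit 3 terminal) is used for all intermediates, and the target is named as the 3,3',3''-tri-O-gallate. TBS = tert-butyldimethylsilyl, Bn = benzyl.

Design remark: in the first cycle the phenol carries a bromine ortho to its oxygen. The bromine is a spectator in the ring closure and leaves a single ortho carbon able to cyclise. It ends up on C8 of unit 2 as the handle for the next formylation, so the dimer never has to be functionalised regioselectively.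

Step 1
Reactants: 1 (−)-epicatechin
Product: 2 5,7,3',4'-tetra-O-benzyl-(−)-epicatechin
Conditions: BnBr (4.4 equiv), K2CO3, DMF, 0 °C to rt, argon
Reagents that add atoms: benzyl bromide, BrCc1ccccc1
Why: Williamson ether synthesis in which carbonate deprotonates only the four phenols, so the secondary C3 hydroxyl stays free and the C2 and C3 stereocentres are not touched.

Step 2
Reactants: 2 5,7,3',4'-tetra-O-benzyl-(−)-epicatechin
Product: 3 8-bromo-5,7,3',4'-tetra-O-benzylepicatechin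
Conditions: NBS (1.0 equiv), CH2Cl2, −40 °C to rt
Reagents that add atoms: N-bromosuccinimide, O=C1CCC(=O)N1Br
Why: Electrophilic aromatic bromination of the phloroglucinol-type ring A, expected at C8 because C6 is shielded by two flanking benzyloxy groups, a regiochemistry established for protected flavan-3-ols.

Step 3
Reactants: 3 8-bromo-5,7,3',4'-tetra-O-benzylepicatechin
Product: 4 8-bromo-3-O-TBS-5,7,3',4'-tetra-O-benzylepicatechin
Conditions: TBSOTf, 2,6-lutidine, CH2Cl2, 0 °C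
Reagents that add atoms: tert-butyldimethylsilyl triflate, CC(C)(C)[Si](C)(C)OS(=O)(=O)C(F)(F)F
Why: Silylation of the only free hydroxyl, which masks O3 of unit 3 against the organolithium of step 4 and the Mitsunobu reaction of step 9 and can be removed later without touching benzyl ethers.

Step 4
Reactants: 4 8-bromo-3-O-TBS-5,7,3',4'-tetra-O-benzylepicatechin
Product: 6 8-formyl-3-O-TBS-5,7,3',4'-tetra-O-benzylepicatechin, via 8-lithioflavan 5 (not isolated)
Conditions: t-BuLi (2.2 equiv), THF, −78 °C; then DMF, −78 °C to 0 °C; aq NH4Cl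
Reagents that add atoms: N,N-dimethylformamide, CN(C)C=O; tert-butyllithium, [Li]C(C)(C)C (lithium of intermediate 5 only)
Why: Bromine–lithium exchange followed by formylation of the aryllithium with DMF (Bouveault aldehyde synthesis), which places the carbon that becomes C4 of unit 2 on C8 of unit 3; the ethers and stereocentres are inert at −78 °C.

Step 5
Reactants: 6 8-formyl-3-O-TBS-5,7,3',4'-tetra-O-benzylepicatechin; 7 3',4'-bis(benzyloxy)acetophenone
Product: 8 (E)-1-[3,4-bis(benzyloxy)phenyl]-3-(3-O-TBS-5,7,3',4'-tetra-O-benzylepicatechin-8-yl)prop-2-en-1-one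
Conditions: KOH, EtOH/THF, rt to 40 °C
Reagents that add atoms: none
Why: Claisen–Schmidt condensation (crossed aldol, then E1cB dehydration) of a non-enolisable aldehyde with the methyl ketone, giving the conjugated E-enone as the thermodynamic alkene; TBS and benzyl ethers tolerate alcoholic hydroxide at this temperature.

Step 6
Reactants: 8 (E)-enone of unit 3
Product: 9 [3,4-bis(benzyloxy)phenyl][(2R,3S)-3-(3-O-TBS-5,7,3',4'-tetra-O-benzylepicatechin-8-yl)oxiran-2-yl]methanone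
Conditions: poly-L-leucine, urea–H2O2, DBU, THF, rt
Reagents that add atoms: hydrogen peroxide (from its urea adduct), OO
Why: Juliá–Colonna epoxidation (peptide-catalysed Weitz–Scheffer reaction) in which hydroperoxide adds to the β-carbon and closes to the trans-epoxide, the L-peptide selecting the enone face that leads to the (αR,βS)-epoxide and so setting C3 and C4 of the future unit 2, while the basic medium spares the acid-labile benzylic epoxide.

Step 7
Reactants: 9 (2R,3S)-epoxy ketone of unit 3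
Product: 10 (S)-[3,4-bis(benzyloxy)phenyl][(2S,3S)-3-(3-O-TBS-5,7,3',4'-tetra-O-benzylepicatechin-8-yl)oxiran-2-yl]methanol (erythro)
Conditions: Zn(BH4)2, Et2O/THF, −30 °C; aq NaHCO3; Et3N-deactivated silica
Reagents that add atoms: none
Why: Chelation-controlled ketone reduction in which zinc bridges the carbonyl and epoxide oxygens and hydride arrives on the face away from the epoxide C–C bond, which should give the erythro (anti) epoxy alcohol with the (S)-carbinol, the C2 epimer required for the inversion in step 9.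

Step 8
Reactants: 11 3,5-bis(benzyloxy)phenol
Product: 12 2-bromo-3,5-bis(benzyloxy)phenol
Conditions: NBS (1.0 equiv), i-Pr2NH (cat.), CH2Cl2, −78 °C to 0 °C
Reagents that add atoms: N-bromosuccinimide, O=C1CCC(=O)N1Br
Why: Amine-catalysed ortho-bromination of a phenol (electrophilic aromatic substitution by an N-bromoamine held at the OH), favouring C2 over the more hindered C4 between the two benzyloxy groups; any para isomer is removed at this early stage.

Step 9
Reactants: 10 erythro epoxy alcohol of unit 3; 12 2-bromo-3,5-bis(benzyloxy)phenol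
Product: 13 (2R,3S)-2-{(R)-[3,4-bis(benzyloxy)phenyl][2-bromo-3,5-bis(benzyloxy)phenoxy]methyl}-3-(3-O-TBS-5,7,3',4'-tetra-O-benzylepicatechin-8-yl)oxirane (in flavan numbering of the future unit 2: 2R aryl ether, trans-3R,4S epoxide)
Conditions: PPh3, DIAD, toluene, 0 °C to rt; basic alumina
Reagents that add atoms: none
Why: Mitsunobu etherification in which the phenoxide displaces the alkoxyphosphonium of the secondary benzylic alcohol with inversion, turning the (S)-carbinol into the (R)-aryl ether that is C2 of unit 2 with the epicatechin configuration, under neutral conditions that leave the epoxide intact.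

Step 10
Reactants: 13 trans-epoxy bromoaryl ether on C8 of unit 3
Product: 14 8-bromo-5,7,3',4'-tetra-O-benzylepicatechin-(4β→8)-3-O-TBS-5,7,3',4'-tetra-O-benzylepicatechin (free O3 on unit 2)
Conditions: BF3·OEt2 (0.3 equiv), CH2Cl2 (5 mM), −78 °C to −40 °C; Et3N quench
Reagents that add atoms: none
Why: BF3 binds the epoxide oxygen and weakens the C4–O bond, which is benzylic to the 2,4,6-trioxygenated ring A of unit 3; the one free ortho carbon of the aryl ether (the other bears bromine) attacks C4 from the face opposite the departing oxygen, and rearomatisation leaves the former epoxide oxygen as the C3 hydroxyl. The closest known reaction type is the Lewis-acid-mediated intramolecular Friedel–Crafts epoxy–arene cyclisation of aryl glycidyl ethers to trans-4-arylchroman-3-ols. Ring C of unit 2 (O1, C2, C3, C4, C4a, C8a) closes in the 6-endo-tet mode through the new C4–C4a bond. The new stereocentre C4 is controlled by the epoxide: anti opening of the trans-(3R,4S)-epoxide inverts C4 and places the unit 3 aryl group trans to O3 (4β), and a more cationic pathway should give the same result because attack anti to the C3 oxygen is favoured in the half-chair transition state. The step needs 6-endo attack at C4 instead of 5-exo attack at C3, secured by the strong benzylic activation of C4, and no erosion at C2 or C3, secured because neither is a bonding site, so the threo ether–epoxide relationship becomes the 2,3-cis ring.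

Step 11
Reactants: 14 bromo dimer with free O3 on unit 2
Product: 15 8-bromo-3-O-TBS-5,7,3',4'-tetra-O-benzylepicatechin-(4β→8)-3-O-TBS-5,7,3',4'-tetra-O-benzylepicatechin
Conditions: TBSOTf, 2,6-lutidine, CH2Cl2, 0 °C to rt
Reagents that add atoms: tert-butyldimethylsilyl triflate, CC(C)(C)[Si](C)(C)OS(=O)(=O)C(F)(F)F
Why: Silylation of the new C3 hydroxyl of unit 2, which would otherwise quench the aryllithium of step 12 and compete in the Mitsunobu reaction of step 16.

Step 12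
Reactants: 15 bis-TBS bromo dimer
Product: 17 8-formyl-3-O-TBS-5,7,3',4'-tetra-O-benzylepicatechin-(4β→8)-3-O-TBS-5,7,3',4'-tetra-O-benzylepicatechin, via 8-lithio dimer 16 (not isolated)
Conditions: t-BuLi (2.2 equiv), THF, −78 °C; then DMF, −78 °C to 0 °C; aq NH4Cl
Reagents that add atoms: N,N-dimethylformamide, CN(C)C=O; tert-butyllithium, [Li]C(C)(C)C (lithium of intermediate 16 only)
Why: Bromine–lithium exchange and DMF formylation as in step 4, now at the bromine that phenol 12 delivered to C8 of unit 2, so the site is fixed by the handle and not by the relative reactivity of the three free ring A positions of the dimer.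

Step 13
Reactants: 17 dimer 8-carbaldehyde; 7 3',4'-bis(benzyloxy)acetophenone
Product: 18 (E)-1-[3,4-bis(benzyloxy)phenyl]-3-(dimer-8-yl)prop-2-en-1-one (dimer-8-yl = 15 with the bromine replaced by the point of attachment)
Conditions: KOH, EtOH/THF, rt to 40 °C
Reagents that add atoms: none
Why: Claisen–Schmidt condensation as in step 5, giving the E-enone that carries the future C2–C3–C4 chain and ring B of unit 1 on C8 of unit 2.

Step 14
Reactants: 18 (E)-enone of the dimer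
Product: 19 [3,4-bis(benzyloxy)phenyl][(2R,3S)-3-(dimer-8-yl)oxiran-2-yl]methanone
Conditions: poly-L-leucine, urea–H2O2, DBU, THF, rt
Reagents that add atoms: hydrogen peroxide (from its urea adduct), OO
Why: Juliá–Colonna epoxidation as in step 6, the L-peptide again controlling the enone face so that the trans-(αR,βS)-epoxide sets C3 and C4 of the future unit 1.

Step 15
Reactants: 19 (2R,3S)-epoxy ketone of the dimer
Product: 20 (S)-[3,4-bis(benzyloxy)phenyl][(2S,3S)-3-(dimer-8-yl)oxiran-2-yl]methanol (erythro)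
Conditions: Zn(BH4)2, Et2O/THF, −30 °C; aq NaHCO3; Et3N-deactivated silica
Reagents that add atoms: none
Why: Chelation-controlled zinc borohydride reduction as in step 7, which should give the erythro epoxy alcohol with the (S)-carbinol.

Step 16
Reactants: 20 erythro epoxy alcohol of the dimer; 11 3,5-bis(benzyloxy)phenol
Product: 21 (2R,3S)-2-{(R)-[3,4-bis(benzyloxy)phenyl][3,5-bis(benzyloxy)phenoxy]methyl}-3-(dimer-8-yl)oxirane
Conditions: PPh3, DIAD, toluene, 0 °C to rt; basic alumina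
Reagents that add atoms: none
Why: Mitsunobu etherification with inversion as in step 9, giving the (R)-aryl ether that is C2 of unit 1; the silyl ethers on O3 of units 2 and 3 leave the epoxy carbinol as the only hydroxyl.

Step 17
Reactants: 21 trans-epoxy aryl ether on C8 of unit 2
Product: 22 5,7,3',4'-tetra-O-benzylepicatechin-(4β→8)-3-O-TBS-5,7,3',4'-tetra-O-benzylepicatechin-(4β→8)-3-O-TBS-5,7,3',4'-tetra-O-benzylepicatechin (free O3 on unit 1)
Conditions: BF3·OEt2 (0.3 equiv), CH2Cl2 (5 mM), −78 °C to −40 °C; Et3N quench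
Reagents that add atoms: none
Why: The same Lewis-acid-mediated 6-endo Friedel–Crafts epoxy–arene cyclisation as in step 10, in which either of the two equivalent ortho carbons of the 3,5-bis(benzyloxy)phenyl ether opens the epoxide at benzylic C4 with inversion, closing ring C of unit 1 and setting its C4 trans to O3 (4β).

Step 18
Reactants: 22 protected trimer with two silyl ethers
Product: 23 dodeca-O-benzylprocyanidin C1 (three free C3 hydroxyls)
Conditions: HF·pyridine, THF/pyridine, 0 °C to rt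
Reagents that add atoms: none
Why: Fluoride-mediated desilylation driven by Si–F bond formation, under buffered conditions that leave the benzyl ethers, the interflavan bonds and all stereocentres untouched.

Step 19
Reactants: 23 dodeca-O-benzylprocyanidin C1 (1 equiv); 24 3,4,5-tris(benzyloxy)benzoic acid (3 equiv are incorporated, one at each C3 hydroxyl)
Product: 25 dodeca-O-benzylprocyanidin C1 3,3',3''-tris[3,4,5-tris(benzyloxy)benzoate]
Conditions: 24 (4.5 equiv), DCC (5 equiv), DMAP (1.5 equiv), CH2Cl2, rt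
Reagents that add atoms: 3,4,5-tris(benzyloxy)benzoic acid (compound 24; three equivalents are incorporated, each as its acyl group), OC(=O)c1cc(OCc2ccccc2)c(OCc2ccccc2)c(OCc2ccccc2)c1
Why: Threefold Steglich esterification in which DCC activates each molecule of acid 24 as its O-acylisourea and DMAP relays the acyl group to a secondary C3 hydroxyl, so that three molecules of 24 are consumed per molecule of 23; the C3–O bonds are not broken, so the configuration is retained.

Step 20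
Reactants: 25 fully benzylated tri-gallate
Product: 26 procyanidin C1 3,3',3''-tri-O-gallate
Conditions: H2 (1 atm), Pd(OH)2/C, THF/MeOH/H2O, rt
Reagents that add atoms: none
Why: Catalytic hydrogenolysis of the 21 benzyl ethers under mild neutral conditions, under which gallate esters, the ring C2–O1 bonds and the interflavan C4–C8 bonds of flavan-3-ol oligomers are expected to survive.

Compound list
1 | (−)-epicatechin | O[C@@H]1Cc2c(O)cc(O)cc2O[C@@H]1c1ccc(O)c(O)c1 | starting material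
2 | 5,7,3',4'-tetra-O-benzyl-(−)-epicatechin, (2R,3R) | O[C@@H]1Cc2c(OCc9ccccc9)cc(OCc9ccccc9)cc2O[C@@H]1c8ccc(OCc9ccccc9)c(OCc9ccccc9)c8 | intermediate
3 | 8-bromo-5,7,3',4'-tetra-O-benzylepicatechin | O[C@@H]1Cc2c(OCc9ccccc9)cc(OCc9ccccc9)c(Br)c2O[C@@H]1c8ccc(OCc9ccccc9)c(OCc9ccccc9)c8 | intermediate
4 | 8-bromo-3-O-TBS-5,7,3',4'-tetra-O-benzylepicatechin | CC(C)(C)[Si](C)(C)O[C@@H]1Cc2c(OCc9ccccc9)cc(OCc9ccccc9)c(Br)c2O[C@@H]1c8ccc(OCc9ccccc9)c(OCc9ccccc9)c8 | intermediate
5 | 8-lithio-3-O-TBS-5,7,3',4'-tetra-O-benzylepicatechin | CC(C)(C)[Si](C)(C)O[C@@H]1Cc2c(OCc9ccccc9)cc(OCc9ccccc9)c([Li])c2O[C@@H]1c8ccc(OCc9ccccc9)c(OCc9ccccc9)c8 | intermediate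
6 | 8-formyl-3-O-TBS-5,7,3',4'-tetra-O-benzylepicatechin | CC(C)(C)[Si](C)(C)O[C@@H]1Cc2c(OCc9ccccc9)cc(OCc9ccccc9)c(C=O)c2O[C@@H]1c8ccc(OCc9ccccc9)c(OCc9ccccc9)c8 | intermediate
7 | 3',4'-bis(benzyloxy)acetophenone | CC(=O)c1ccc(OCc2ccccc2)c(OCc2ccccc2)c1 | starting material
8 | (E)-1-[3,4-bis(benzyloxy)phenyl]-3-(3-O-TBS-5,7,3',4'-tetra-O-benzylepicatechin-8-yl)prop-2-en-1-one | O=C(/C=C/c2c(OCc9ccccc9)cc(OCc9ccccc9)c3c2O[C@H](c8ccc(OCc9ccccc9)c(OCc9ccccc9)c8)[C@H](O[Si](C)(C)C(C)(C)C)C3)c8ccc(OCc9ccccc9)c(OCc9ccccc9)c8 | intermediate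
9 | [3,4-bis(benzyloxy)phenyl][(2R,3S)-3-(3-O-TBS-5,7,3',4'-tetra-O-benzylepicatechin-8-yl)oxiran-2-yl]methanone | O=C([C@@H]1O[C@H]1c2c(OCc9ccccc9)cc(OCc9ccccc9)c3c2O[C@H](c8ccc(OCc9ccccc9)c(OCc9ccccc9)c8)[C@H](O[Si](C)(C)C(C)(C)C)C3)c8ccc(OCc9ccccc9)c(OCc9ccccc9)c8 | intermediate
10 | (S)-[3,4-bis(benzyloxy)phenyl][(2S,3S)-3-(3-O-TBS-5,7,3',4'-tetra-O-benzylepicatechin-8-yl)oxiran-2-yl]methanol, erythro | O[C@@H](c8ccc(OCc9ccccc9)c(OCc9ccccc9)c8)[C@@H]1O[C@H]1c2c(OCc9ccccc9)cc(OCc9ccccc9)c3c2O[C@H](c8ccc(OCc9ccccc9)c(OCc9ccccc9)c8)[C@H](O[Si](C)(C)C(C)(C)C)C3 | intermediate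
11 | 3,5-bis(benzyloxy)phenol | Oc1cc(OCc2ccccc2)cc(OCc2ccccc2)c1 | starting material
12 | 2-bromo-3,5-bis(benzyloxy)phenol | Oc1cc(OCc2ccccc2)cc(OCc2ccccc2)c1Br | intermediate
13 | (2R,3S)-2-{(R)-[3,4-bis(benzyloxy)phenyl][2-bromo-3,5-bis(benzyloxy)phenoxy]methyl}-3-(3-O-TBS-5,7,3',4'-tetra-O-benzylepicatechin-8-yl)oxirane (precursor of the key step) | c2c(OCc9ccccc9)cc(OCc9ccccc9)c(Br)c2O[C@H](c8ccc(OCc9ccccc9)c(OCc9ccccc9)c8)[C@@H]1O[C@H]1c2c(OCc9ccccc9)cc(OCc9ccccc9)c3c2O[C@H](c8ccc(OCc9ccccc9)c(OCc9ccccc9)c8)[C@H](O[Si](C)(C)C(C)(C)C)C3 | intermediate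
14 | 8-bromo-5,7,3',4'-tetra-O-benzylepicatechin-(4β→8)-3-O-TBS-5,7,3',4'-tetra-O-benzylepicatechin (product of the key step) | O[C@@H]1[C@@H](c2c(OCc9ccccc9)cc(OCc9ccccc9)c3c2O[C@H](c8ccc(OCc9ccccc9)c(OCc9ccccc9)c8)[C@H](O[Si](C)(C)C(C)(C)C)C3)c2c(OCc9ccccc9)cc(OCc9ccccc9)c(Br)c2O[C@@H]1c8ccc(OCc9ccccc9)c(OCc9ccccc9)c8 | intermediate
15 | 8-bromo-3-O-TBS-5,7,3',4'-tetra-O-benzylepicatechin-(4β→8)-3-O-TBS-5,7,3',4'-tetra-O-benzylepicatechin | CC(C)(C)[Si](C)(C)O[C@@H]1[C@@H](c2c(OCc9ccccc9)cc(OCc9ccccc9)c3c2O[C@H](c8ccc(OCc9ccccc9)c(OCc9ccccc9)c8)[C@H](O[Si](C)(C)C(C)(C)C)C3)c2c(OCc9ccccc9)cc(OCc9ccccc9)c(Br)c2O[C@@H]1c8ccc(OCc9ccccc9)c(OCc9ccccc9)c8 | intermediate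
16 | 8-lithio derivative of the bis-TBS dimer (lithium on C8 of unit 2) | CC(C)(C)[Si](C)(C)O[C@@H]1[C@@H](c2c(OCc9ccccc9)cc(OCc9ccccc9)c3c2O[C@H](c8ccc(OCc9ccccc9)c(OCc9ccccc9)c8)[C@H](O[Si](C)(C)C(C)(C)C)C3)c2c(OCc9ccccc9)cc(OCc9ccccc9)c([Li])c2O[C@@H]1c8ccc(OCc9ccccc9)c(OCc9ccccc9)c8 | intermediate
17 | 8-formyl-3-O-TBS-5,7,3',4'-tetra-O-benzylepicatechin-(4β→8)-3-O-TBS-5,7,3',4'-tetra-O-benzylepicatechin | CC(C)(C)[Si](C)(C)O[C@@H]1[C@@H](c2c(OCc9ccccc9)cc(OCc9ccccc9)c3c2O[C@H](c8ccc(OCc9ccccc9)c(OCc9ccccc9)c8)[C@H](O[Si](C)(C)C(C)(C)C)C3)c2c(OCc9ccccc9)cc(OCc9ccccc9)c(C=O)c2O[C@@H]1c8ccc(OCc9ccccc9)c(OCc9ccccc9)c8 | intermediate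
18 | (E)-1-[3,4-bis(benzyloxy)phenyl]-3-(dimer-8-yl)prop-2-en-1-one | O=C(/C=C/c4c(OCc9ccccc9)cc(OCc9ccccc9)c5c4O[C@H](c8ccc(OCc9ccccc9)c(OCc9ccccc9)c8)[C@H](O[Si](C)(C)C(C)(C)C)[C@H]5c2c(OCc9ccccc9)cc(OCc9ccccc9)c3c2O[C@H](c8ccc(OCc9ccccc9)c(OCc9ccccc9)c8)[C@H](O[Si](C)(C)C(C)(C)C)C3)c8ccc(OCc9ccccc9)c(OCc9ccccc9)c8 | intermediate
19 | [3,4-bis(benzyloxy)phenyl][(2R,3S)-3-(dimer-8-yl)oxiran-2-yl]methanone | O=C([C@@H]1O[C@H]1c4c(OCc9ccccc9)cc(OCc9ccccc9)c5c4O[C@H](c8ccc(OCc9ccccc9)c(OCc9ccccc9)c8)[C@H](O[Si](C)(C)C(C)(C)C)[C@H]5c2c(OCc9ccccc9)cc(OCc9ccccc9)c3c2O[C@H](c8ccc(OCc9ccccc9)c(OCc9ccccc9)c8)[C@H](O[Si](C)(C)C(C)(C)C)C3)c8ccc(OCc9ccccc9)c(OCc9ccccc9)c8 | intermediate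
20 | (S)-[3,4-bis(benzyloxy)phenyl][(2S,3S)-3-(dimer-8-yl)oxiran-2-yl]methanol, erythro | O[C@@H](c8ccc(OCc9ccccc9)c(OCc9ccccc9)c8)[C@@H]1O[C@H]1c4c(OCc9ccccc9)cc(OCc9ccccc9)c5c4O[C@H](c8ccc(OCc9ccccc9)c(OCc9ccccc9)c8)[C@H](O[Si](C)(C)C(C)(C)C)[C@H]5c2c(OCc9ccccc9)cc(OCc9ccccc9)c3c2O[C@H](c8ccc(OCc9ccccc9)c(OCc9ccccc9)c8)[C@H](O[Si](C)(C)C(C)(C)C)C3 | intermediate
21 | (2R,3S)-2-{(R)-[3,4-bis(benzyloxy)phenyl][3,5-bis(benzyloxy)phenoxy]methyl}-3-(dimer-8-yl)oxirane | c2c(OCc9ccccc9)cc(OCc9ccccc9)cc2O[C@H](c8ccc(OCc9ccccc9)c(OCc9ccccc9)c8)[C@@H]1O[C@H]1c4c(OCc9ccccc9)cc(OCc9ccccc9)c5c4O[C@H](c8ccc(OCc9ccccc9)c(OCc9ccccc9)c8)[C@H](O[Si](C)(C)C(C)(C)C)[C@H]5c2c(OCc9ccccc9)cc(OCc9ccccc9)c3c2O[C@H](c8ccc(OCc9ccccc9)c(OCc9ccccc9)c8)[C@H](O[Si](C)(C)C(C)(C)C)C3 | intermediate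
22 | 5,7,3',4'-tetra-O-benzylepicatechin-(4β→8)-3-O-TBS-5,7,3',4'-tetra-O-benzylepicatechin-(4β→8)-3-O-TBS-5,7,3',4'-tetra-O-benzylepicatechin | O[C@@H]1[C@@H](c4c(OCc9ccccc9)cc(OCc9ccccc9)c5c4O[C@H](c8ccc(OCc9ccccc9)c(OCc9ccccc9)c8)[C@H](O[Si](C)(C)C(C)(C)C)[C@H]5c2c(OCc9ccccc9)cc(OCc9ccccc9)c3c2O[C@H](c8ccc(OCc9ccccc9)c(OCc9ccccc9)c8)[C@H](O[Si](C)(C)C(C)(C)C)C3)c2c(OCc9ccccc9)cc(OCc9ccccc9)cc2O[C@@H]1c8ccc(OCc9ccccc9)c(OCc9ccccc9)c8 | intermediate
23 | dodeca-O-benzylprocyanidin C1 (three free C3 hydroxyls) | O[C@@H]1[C@@H](c4c(OCc9ccccc9)cc(OCc9ccccc9)c5c4O[C@H](c8ccc(OCc9ccccc9)c(OCc9ccccc9)c8)[C@H](O)[C@H]5c2c(OCc9ccccc9)cc(OCc9ccccc9)c3c2O[C@H](c8ccc(OCc9ccccc9)c(OCc9ccccc9)c8)[C@H](O)C3)c2c(OCc9ccccc9)cc(OCc9ccccc9)cc2O[C@@H]1c8ccc(OCc9ccccc9)c(OCc9ccccc9)c8 | intermediate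
24 | 3,4,5-tris(benzyloxy)benzoic acid | OC(=O)c1cc(OCc2ccccc2)c(OCc2ccccc2)c(OCc2ccccc2)c1 | starting material
25 | dodeca-O-benzylprocyanidin C1 3,3',3''-tris[3,4,5-tris(benzyloxy)benzoate] | O=C(O[C@@H]1[C@@H](c4c(OCc9ccccc9)cc(OCc9ccccc9)c5c4O[C@H](c8ccc(OCc9ccccc9)c(OCc9ccccc9)c8)[C@H](OC(=O)c7cc(OCc9ccccc9)c(OCc9ccccc9)c(OCc9ccccc9)c7)[C@H]5c2c(OCc9ccccc9)cc(OCc9ccccc9)c3c2O[C@H](c8ccc(OCc9ccccc9)c(OCc9ccccc9)c8)[C@H](OC(=O)c7cc(OCc9ccccc9)c(OCc9ccccc9)c(OCc9ccccc9)c7)C3)c2c(OCc9ccccc9)cc(OCc9ccccc9)cc2O[C@@H]1c8ccc(OCc9ccccc9)c(OCc9ccccc9)c8)c7cc(OCc9ccccc9)c(OCc9ccccc9)c(OCc9ccccc9)c7 | intermediate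
26 | procyanidin C1 3,3',3''-tri-O-gallate | O=C(O[C@@H]1[C@@H](c2c(O)cc(O)c3c2O[C@H](c2ccc(O)c(O)c2)[C@H](OC(=O)c2cc(O)c(O)c(O)c2)C3)c2c(O)cc(O)c([C@H]3c4c(O)cc(O)cc4O[C@H](c4ccc(O)c(O)c4)[C@@H]3OC(=O)c3cc(O)c(O)c(O)c3)c2O[C@@H]1c1ccc(O)c(O)c1)c1cc(O)c(O)c(O)c1 | target

Total step count: 20. Longest linear sequence: 19 steps (steps 1–7 and 9–20, from 1 to 26); step 8 is the only side-branch step.

Steps most likely to fail

Step 10 (and its repeat, step 17). After the C4–O bond ionises, the C3 hydrogen may migrate to give the C3 ketone (Meinwald rearrangement), the cation may be captured intermolecularly, or the ring may close without clean inversion. The fallback makes the interflavan bond by the conventional intermolecular condensation and sets out from 3 and 2. Bromide 3 is oxidised at C4 with DDQ in CH2Cl2 containing ethylene glycol to 8-bromo-4β-(2-hydroxyethoxy)-5,7,3',4'-tetra-O-benzylepicatechin F1. Compound 2 is silylated (TBSOTf, 2,6-lutidine) to 3-O-TBS-5,7,3',4'-tetra-O-benzylepicatechin F2. TMSOTf-promoted Friedel–Crafts condensation of F1 with an excess of F2 (CH2Cl2, −78 °C) should then give 14, where the route is rejoined; the C8 bromine of F1 blocks self-condensation and attack trans to O3 sets 4β.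

Step 6 (and its repeat, step 14). Oxygen transfer to the β-carbon may be slow or absent, because that carbon is deactivated by three oxygen donors and flanked by two ortho substituents, and the bulky chiral aryl group may lower the facial selectivity. The fallback changes from nucleophilic to hydroxyl-directed electrophilic epoxidation and sets out from 8. Corey–Bakshi–Shibata reduction ((S)-2-methyl-CBS-oxazaborolidine, catecholborane, toluene, −78 °C), with the catalyst enantiomer chosen on the premise that the aryl group acts as the larger ketone substituent, should give (R,E)-1-[3,4-bis(benzyloxy)phenyl]-3-(3-O-TBS-5,7,3',4'-tetra-O-benzylepicatechin-8-yl)prop-2-en-1-ol F3. Sharpless epoxidation of F3 with Ti(OiPr)4, L-(+)-diisopropyl tartrate and t-BuOOH (4 Å sieves, CH2Cl2, −20 °C), the matched pairing for the (R)-carbinol, should give the erythro epoxy alcohol 10, where the route is rejoined; steps 6 and 7 are replaced.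

Step 16 (and the analogous step 9). The alkoxyphosphonium at the electron-rich benzylic carbon may ionise, so that inversion is lost or elimination occurs, and the hindered dimer may react too slowly. The fallback forms the aryl–oxygen bond instead of the alkyl–oxygen bond and sets out from epoxy ketone 19. Reagent-controlled reduction with (R)-2-methyl-CBS-oxazaborolidine and catecholborane should give the threo alcohol (R)-[3,4-bis(benzyloxy)phenyl][(2S,3S)-3-(dimer-8-yl)oxiran-2-yl]methanol F4, the C2 epimer of 20. Palladium-catalysed C–O coupling of F4 with 1-bromo-3,5-bis(benzyloxy)benzene ([Pd(allyl)Cl]2, tBuBrettPhos, Cs2CO3, toluene, 60 °C), which retains the carbinol configuration, should give 21, where the route is rejoined.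

Further compounds
F1 | step 10 | 8-bromo-4β-(2-hydroxyethoxy)-5,7,3',4'-tetra-O-benzylepicatechin | O[C@@H]1[C@@H](OCCO)c2c(OCc9ccccc9)cc(OCc9ccccc9)c(Br)c2O[C@@H]1c8ccc(OCc9ccccc9)c(OCc9ccccc9)c8
F2 | step 10 | 3-O-TBS-5,7,3',4'-tetra-O-benzylepicatechin | CC(C)(C)[Si](C)(C)O[C@@H]1Cc2c(OCc9ccccc9)cc(OCc9ccccc9)cc2O[C@@H]1c8ccc(OCc9ccccc9)c(OCc9ccccc9)c8
F3 | step 6 | (R,E)-1-[3,4-bis(benzyloxy)phenyl]-3-(3-O-TBS-5,7,3',4'-tetra-O-benzylepicatechin-8-yl)prop-2-en-1-ol | O[C@@H](c8ccc(OCc9ccccc9)c(OCc9ccccc9)c8)/C=C/c2c(OCc9ccccc9)cc(OCc9ccccc9)c3c2O[C@H](c8ccc(OCc9ccccc9)c(OCc9ccccc9)c8)[C@H](O[Si](C)(C)C(C)(C)C)C3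
F4 | step 16 | (R)-[3,4-bis(benzyloxy)phenyl][(2S,3S)-3-(dimer-8-yl)oxiran-2-yl]methanol, threo | O[C@H](c8ccc(OCc9ccccc9)c(OCc9ccccc9)c8)[C@@H]1O[C@H]1c4c(OCc9ccccc9)cc(OCc9ccccc9)c5c4O[C@H](c8ccc(OCc9ccccc9)c(OCc9ccccc9)c8)[C@H](O[Si](C)(C)C(C)(C)C)[C@H]5c2c(OCc9ccccc9)cc(OCc9ccccc9)c3c2O[C@H](c8ccc(OCc9ccccc9)c(OCc9ccccc9)c8)[C@H](O[Si](C)(C)C(C)(C)C)C3
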